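**Retrosynthetic overview**
1. The all-cis (2R,3R,4R) target comes from its C3 methyl ester (hydride reduction), and that from a 2-aryl-4-benzyl-4,5-dihydrofuran-3-carboxylate by syn-hydrogenation of C2=C3 opposite the C4 benzyl group, which sets C2 and C3.
2. The dihydrofuran ester comes from an acyclic alkynol, CO and MeOH in one palladium-catalysed operation: 5-endo-dig attack of the C5 hydroxyl oxygen on the aryl-bearing alkyne carbon closes the ring (bond O1–C2), and the C3–Pd bond is carbonylated to the carbon that becomes CH2OH.
3. Enabling feature: in the oxolane, O1 sits between an unsubstituted C5H2 and C2, which carries the electron-rich 3,4,5-trimethoxyphenyl ring, and C3 carries one exocyclic carbon. C2–C3 therefore maps onto an arylalkyne, the CH2OH carbon onto CO, and the cis,cis C2/C3/C4 triad onto one preset centre (C4) plus one face-selective hydrogenation.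
4. The alkynol comes from a 1,2-diol (glycol cleavage, reduction), made by C3-selective opening of a Sharpless epoxy alcohol with an aluminium acetylide; the E-allylic alcohol comes from a Stille coupling.
5. Ring order: the oxolane is the only ring formed (step 5); both arenes are bought.

Key step: step 5

Remark on the chemistry: the target is read as the all-cis oxolane, with the aryl, hydroxymethyl and benzyl groups on one face of the ring.

**Step 1**
Reactants: 1 4-(chloromethyl)-1,2-dimethoxybenzene; 2 (2E)-3-(tributylstannyl)prop-2-en-1-ol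
Product: 3 (2E)-4-(3,4-dimethoxyphenyl)but-2-en-1-ol
Conditions: Pd2(dba)3 (2.5 mol %), P(2-furyl)3 (10 mol %), THF, 65 °C
Reagents that add atoms: none
Why: Migita–Kosugi–Stille coupling, in which zerovalent palladium inserts into the benzylic C–Cl bond and the alkenylstannane transfers its alkenyl group with retention, should give the E-allylic alcohol with the free hydroxyl untouched; no stereocentre is formed.

**Step 2**
Reactants: 3 (2E)-4-(3,4-dimethoxyphenyl)but-2-en-1-ol
Product: 4 [(2R,3R)-3-[(3,4-dimethoxyphenyl)methyl]oxiran-2-yl]methanol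
Conditions: Ti(OiPr)4 (10 mol %), diethyl D-(−)-tartrate (12 mol %), t-BuOOH (2 equiv, decane), 4 Å MS, CH2Cl2, −20 °C
Reagents that add atoms: tert-butyl hydroperoxide, CC(C)(C)OO
Why: Sharpless asymmetric epoxidation, in which the Ti(OiPr)4–D-(−)-tartrate complex binds the allylic hydroxyl and delivers the peroxide oxygen to one enantioface of the E-alkene, should set both epoxide carbons as (2R,3R) under reagent control.

**Step 3**
Reactants: 4 [(2R,3R)-3-[(3,4-dimethoxyphenyl)methyl]oxiran-2-yl]methanol; 5 5-ethynyl-1,2,3-trimethoxybenzene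
Product: 8 (2S,3R)-3-[(3,4-dimethoxyphenyl)methyl]-5-(3,4,5-trimethoxyphenyl)pent-4-yne-1,2-diol, via lithium acetylide 6 (not isolated), via diethylalkynylalane 7 (not isolated)
Conditions: 5 (3 equiv), n-BuLi, toluene, 0 °C; Et2AlCl, 0 °C; then 4, toluene/CH2Cl2, 0 °C to rt; 1 M HCl work-up
Reagents that add atoms: none
Why: Opening of a 2,3-epoxy alcohol by an aluminium acetylide, in which the alane is anchored as the C1 alkoxide and transfers the alkynyl group to C3 in an SN2 manner, should give the 1,2-diol with inversion at C3 (the descriptor stays R because the ligand priorities change).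

**Step 4**
Reactants: 8 (2S,3R)-3-[(3,4-dimethoxyphenyl)methyl]-5-(3,4,5-trimethoxyphenyl)pent-4-yne-1,2-diol
Product: 10 (2R)-2-[(3,4-dimethoxyphenyl)methyl]-4-(3,4,5-trimethoxyphenyl)but-3-yn-1-ol, via alkynyl aldehyde 9 (not isolated)
Conditions: NaIO4 on silica gel, CH2Cl2, 0 °C; filtrate into NaBH4, CeCl3·7H2O, MeOH, −40 °C
Reagents that add atoms: none
Why: Malaprade glycol cleavage followed at once by Luche reduction removes C1 as formaldehyde and turns C2 into the primary alcohol, and because the cleavage is neutral and the aldehyde is reduced cold without isolation the propargylic centre should not enolise.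

**Step 5**
Reactants: 10 (2R)-2-[(3,4-dimethoxyphenyl)methyl]-4-(3,4,5-trimethoxyphenyl)but-3-yn-1-ol
Product: 11 methyl (4R)-4-[(3,4-dimethoxyphenyl)methyl]-2-(3,4,5-trimethoxyphenyl)-4,5-dihydrofuran-3-carboxylate
Conditions: PdI2 (2 mol %), KI (20 mol %), CO (32 atm), air (8 atm), MeOH, 100 °C
Reagents that add atoms: carbon monoxide, [C-]#[O+]; methanol, CO
Why: Mechanism: PdI2 (divalent palladium, present as PdI4 2−) activates the alkyne, the C5 hydroxyl oxygen adds anti to the alkyne carbon that carries the trimethoxyphenyl ring (bond O1–C2), and the 3-palladated 4,5-dihydrofuran inserts CO and is methanolysed to the ester, while zerovalent palladium is returned to PdI2 by HI and O2. The closest known reaction type is the PdI2/KI oxidative heterocyclisation–alkoxycarbonylation of 3-yne-1,2-diols, which gives furan-3-carboxylates and, where aromatisation is blocked, 4-methylene-4,5-dihydrofuran-3-carboxylates through the same 5-endo-dig step; here three components (10, CO, MeOH) are joined and the ring and full carbon skeleton of the target result from an acyclic alcohol. The oxolane ring is closed in the 5-endo-dig mode. No new stereocentre is formed (C2 and C3 leave as sp2 carbons), and the C4 centre, which carries H and no leaving group, is not touched, so the product should stay at the dihydrofuran level. The step needs oxygen attack at the distal alkyne carbon and CO insertion before protonolysis: 4-exo closure is not accessible, the electron-rich aryl group polarises the alkyne toward C2, and the high CO pressure favours acylpalladium formation.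

**Step 6**
Reactants: 11 methyl (4R)-4-[(3,4-dimethoxyphenyl)methyl]-2-(3,4,5-trimethoxyphenyl)-4,5-dihydrofuran-3-carboxylate
Product: 12 methyl (2R,3S,4R)-4-[(3,4-dimethoxyphenyl)methyl]-2-(3,4,5-trimethoxyphenyl)oxolane-3-carboxylate
Conditions: H2 (40 bar), 5 % Rh/Al2O3, EtOAc, 25 °C
Reagents that add atoms: none
Why: Heterogeneous syn-hydrogenation of a cyclic beta-alkoxyacrylate should deliver both hydrogens to the C2=C3 face opposite the C4 benzyl group (substrate control), which places the aryl group at C2 and the ester at C3 cis to that benzyl group and to each other; Rh/Al2O3 is chosen as the metal least prone to cleave the benzylic C2–O1 bond.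

**Step 7**
Reactants: 12 methyl (2R,3S,4R)-4-[(3,4-dimethoxyphenyl)methyl]-2-(3,4,5-trimethoxyphenyl)oxolane-3-carboxylate
Product: 13 [(2R,3R,4R)-4-[(3,4-dimethoxyphenyl)methyl]-2-(3,4,5-trimethoxyphenyl)oxolan-3-yl]methanol
Conditions: LiAlH4, THF, −20 to 0 °C; then H2O, 15 % aq. NaOH, H2O
Reagents that add atoms: none
Why: Hydride reduction of the ester with LiAlH4 should convert the C3 carboxylate carbon into the CH2OH group faster than the ester can enolise, so the three ring stereocentres are carried into 13 unchanged (the C3 descriptor changes from S to R only through ligand priorities).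

**Compound list**
1 | 4-(chloromethyl)-1,2-dimethoxybenzene | COc1ccc(CCl)cc1OC | starting material
2 | (2E)-3-(tributylstannyl)prop-2-en-1-ol | CCCC[Sn](CCCC)(CCCC)/C=C/CO | starting material
3 | (2E)-4-(3,4-dimethoxyphenyl)but-2-en-1-ol | COc1ccc(C/C=C/CO)cc1OC | intermediate
4 | [(2R,3R)-3-[(3,4-dimethoxyphenyl)methyl]oxiran-2-yl]methanol | OC[C@H]1O[C@@H]1Cc1ccc(OC)c(OC)c1 | intermediate
5 | 5-ethynyl-1,2,3-trimethoxybenzene | COc1cc(C#C)cc(OC)c1OC | starting material
6 | lithium (3,4,5-trimethoxyphenyl)acetylide | [Li]C#Cc1cc(OC)c(OC)c(OC)c1 | intermediate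
7 | diethyl[(3,4,5-trimethoxyphenyl)ethynyl]alane | CC[Al](CC)C#Cc1cc(OC)c(OC)c(OC)c1 | intermediate
8 | (2S,3R)-3-[(3,4-dimethoxyphenyl)methyl]-5-(3,4,5-trimethoxyphenyl)pent-4-yne-1,2-diol | COc1ccc(C[C@@H]([C@H](O)CO)C#Cc2cc(OC)c(OC)c(OC)c2)cc1OC | intermediate
9 | (2R)-2-[(3,4-dimethoxyphenyl)methyl]-4-(3,4,5-trimethoxyphenyl)but-3-ynal | COc1ccc(C[C@@H](C=O)C#Cc2cc(OC)c(OC)c(OC)c2)cc1OC | intermediate
10 | (2R)-2-[(3,4-dimethoxyphenyl)methyl]-4-(3,4,5-trimethoxyphenyl)but-3-yn-1-ol | COc1ccc(C[C@@H](CO)C#Cc2cc(OC)c(OC)c(OC)c2)cc1OC | intermediate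
11 | methyl (4R)-4-[(3,4-dimethoxyphenyl)methyl]-2-(3,4,5-trimethoxyphenyl)-4,5-dihydrofuran-3-carboxylate | COc1ccc(C[C@H]2COC(c3cc(OC)c(OC)c(OC)c3)=C2C(=O)OC)cc1OC | intermediate
12 | methyl (2R,3S,4R)-4-[(3,4-dimethoxyphenyl)methyl]-2-(3,4,5-trimethoxyphenyl)oxolane-3-carboxylate | COc1ccc(C[C@H]2CO[C@@H](c3cc(OC)c(OC)c(OC)c3)[C@H]2C(=O)OC)cc1OC | intermediate
13 | [(2R,3R,4R)-4-[(3,4-dimethoxyphenyl)methyl]-2-(3,4,5-trimethoxyphenyl)oxolan-3-yl]methanol | COc1ccc(C[C@H]2CO[C@@H](c3cc(OC)c(OC)c(OC)c3)[C@H]2CO)cc1OC | target

Total step count: 7. Longest linear sequence: 7 steps (1 and 2 to 13; alkyne 5 enters at step 3).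

**Steps most likely to fail**

Step 5 (key step). What may go wrong: protonolysis of the vinylpalladium intermediate before CO insertion, which would give cycloisomerisation without the ester carbon. Alternatively, a methoxycarbonylpalladium species may add across the alkyne, so that carbonylation runs without ring closure through oxygen. Fallback: setting out from 10, the two events are separated. Iodine-induced 5-endo-dig cyclisation (I2, NaHCO3, MeCN, 0 °C) should give the 3-iodo-4,5-dihydrofuran F1. Its C3–I bond is then methoxycarbonylated under palladium catalysis (PdCl2(PPh3)2, CO 1 atm, Et3N, MeOH/DMF, 60 °C). This returns to the route at 11.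

Step 6. What may go wrong: hydrogenolysis of the benzylic C2–O1 bond, partial saturation of an electron-rich arene on rhodium, or slow uptake by the tetrasubstituted push–pull double bond. Fallback: setting out from 11, the ester is reduced first (i-Bu2AlH, CH2Cl2, −78 °C) to the allylic alcohol F2. The now electron-rich alkene is then hydrogenated homogeneously under hydroxyl direction ([Ir(cod)(PCy3)(py)]PF6, H2 1 atm, CH2Cl2, 0 °C). The metal is held by the CH2OH group while the C4 benzyl group still blocks one face, so the same all-cis product is expected. The route is rejoined directly at 13, and step 7 is not needed.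

Step 3. What may go wrong: competing attack at C2, or participation of the electron-rich dimethoxyphenyl ring in the Lewis-acid-activated epoxide (aryl shift); both would erode the supply of the C3-alkynylated diol. Fallback: setting out from 3, the propargylic centre is made by catalytic asymmetric allylic substitution instead of epoxide opening. Alcohol 3 is converted into the allylic phosphate F3 (ClP(O)(OEt)2, pyridine, DMAP, CH2Cl2). F3 then undergoes copper-catalysed, SN2′-selective enantioselective substitution (CuCl2·2H2O, chiral sulfonate-bearing N-heterocyclic carbene ligand, THF, −30 °C) with the diisobutyl(alkynyl)alane F4, made from 5 with i-Bu2AlH and catalytic Et3N. The ligand enantiomer is chosen to give the 1,4-enyne F5. Lemieux–Johnson cleavage of its vinyl group (OsO4 cat., NaIO4, 2,6-lutidine, dioxane/H2O) gives aldehyde 9, where the route is rejoined; reduction as in step 4 leads to 10.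

**Further compounds**
F1 | step 5 | (4S)-4-[(3,4-dimethoxyphenyl)methyl]-3-iodo-2-(3,4,5-trimethoxyphenyl)-4,5-dihydrofuran | COc1ccc(C[C@H]2COC(c3cc(OC)c(OC)c(OC)c3)=C2I)cc1OC
F2 | step 6 | [(4R)-4-[(3,4-dimethoxyphenyl)methyl]-2-(3,4,5-trimethoxyphenyl)-4,5-dihydrofuran-3-yl]methanol | COc1ccc(C[C@H]2COC(c3cc(OC)c(OC)c(OC)c3)=C2CO)cc1OC
F3 | step 3 | diethyl (2E)-4-(3,4-dimethoxyphenyl)but-2-en-1-yl phosphate | CCOP(=O)(OCC)OC/C=C/Cc1ccc(OC)c(OC)c1
F4 | step 3 | bis(2-methylpropyl)[(3,4,5-trimethoxyphenyl)ethynyl]alane | CC(C)C[Al](CC(C)C)C#Cc1cc(OC)c(OC)c(OC)c1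
F5 | step 3 | 5-[(3S)-3-[(3,4-dimethoxyphenyl)methyl]pent-4-en-1-yn-1-yl]-1,2,3-trimethoxybenzene | COc1ccc(C[C@@H](C=C)C#Cc2cc(OC)c(OC)c(OC)c2)cc1OC
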